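## Retrosynthetic overview

- The strategy rests on ring B, which carries a substituent on each of its six carbons (C5 alkyl, C6 O, C7 O, C8 CH3, C9 O, C10 CH3; labdane numbering). It is carried as a 2,6-dimethyl-3,4-dioxygenated phenol and dearomatised by closing the C1–C10 bond.
- Target ⇒ C6 MOM cleavage, C3 acetate, lactone C15(=O)–O–C16 ⇒ 5α-H/6β-O by hydrogenation of C5=C6 ⇒ tetrahydrofuran ring (C9–O) by oxa-Michael addition of the C13 hydroxyl to a Δ8-7-ketone.
- Δ8-7-ketone ⇒ dienone 19 plus a side-chain organolithium (C11–C16, from (R)-malic acid), joined by 1,2-addition at C9 and 1,3-carbonyl transposition.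
- Dienone 19 ⇒ iodoalkyl phenol 17 (phenolate ortho C-alkylation). 17 ⇒ 2,6-dimethylhydroquinone by prenyl ether Claisen rearrangement (C4–C5), ortho-oxygenation (C7–O) and asymmetric allylation (C3).
- Ring order: ring B (as the arene, from the start) → ring A (step 12) → tetrahydrofuran ring (step 23) → lactone ring (step 26).

Key step: step 12

Remark on the chemistry: atoms carry labdane numbers throughout. The allylborane made from (−)-Ipc2BOMe is assumed to add to the Si face of aldehyde 9, as it does with pivalaldehyde.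

## Route

Step 1
Reactants: 1 2,6-dimethylhydroquinone; 2 prenyl bromide
Product: 3 2,6-dimethyl-4-(3-methylbut-2-enyloxy)phenol
Conditions: K2CO3, acetone, reflux
Reagents that add atoms: none
Why: Williamson etherification should take the unhindered hydroxyl, because the one flanked by two methyls is less acidic and shielded.

Step 2
Reactants: 3 2,6-dimethyl-4-(3-methylbut-2-enyloxy)phenol
Product: 4 2-benzyloxy-1,3-dimethyl-5-(3-methylbut-2-enyloxy)benzene
Conditions: BnBr, K2CO3, DMF, 60 °C
Reagents that add atoms: benzyl bromide, BrCc1ccccc1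
Why: Williamson benzylation masks the hindered hydroxyl (the later C9 phenol) so that the ring cannot be oxidised to a para-quinone in step 4.

Step 3
Reactants: 4 2-benzyloxy-1,3-dimethyl-5-(3-methylbut-2-enyloxy)benzene
Product: 5 4-benzyloxy-3,5-dimethyl-2-(2-methylbut-3-en-2-yl)phenol
Conditions: Eu(fod)3 [fod = 6,6,7,7,8,8,8-heptafluoro-2,2-dimethyloctane-3,5-dionate] (10 mol %), CHCl3, 80 °C, sealed tube
Reagents that add atoms: none
Why: The aromatic Claisen rearrangement ([3,3]) of the prenyl ether delivers the 1,1-dimethylallyl group (quaternary C4 on C5) to one of two equivalent ortho carbons, and Lewis-acid catalysis keeps the temperature below that of the abnormal Claisen pathway.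

Step 4
Reactants: 5 4-benzyloxy-3,5-dimethyl-2-(2-methylbut-3-en-2-yl)phenol
Product: 7 4-benzyloxy-3,5-dimethyl-6-(2-methylbut-3-en-2-yl)benzene-1,2-diol, via o-quinone 6 (not isolated)
Conditions: IBX, DMF, rt; then Na2S2O4 aq., EtOAc
Reagents that add atoms: 2-iodoxybenzoic acid (IBX), O=C1OI(=O)(O)c2ccccc12
Why: IBX ortho-oxygenation of an electron-rich phenol transfers oxygen within the aryloxy-iodine intermediate to the only free ortho carbon (C7), and dithionite reduces the o-quinone to the catechol.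

Step 5
Reactants: 7 4-benzyloxy-3,5-dimethyl-6-(2-methylbut-3-en-2-yl)benzene-1,2-diol
Product: 8 1-benzyloxy-3,4-bis(methoxymethoxy)-2,6-dimethyl-5-(2-methylbut-3-en-2-yl)benzene
Conditions: NaH, MOMCl, DMF, 0 °C → rt
Reagents that add atoms: chloromethyl methyl ether, COCCl
Why: Double O-alkylation of the catechol dianion gives the two acetal ethers that later become the C6 and C7 enol ethers.

Step 6
Reactants: 8 1-benzyloxy-3,4-bis(methoxymethoxy)-2,6-dimethyl-5-(2-methylbut-3-en-2-yl)benzene
Product: 9 2-[5-benzyloxy-2,3-bis(methoxymethoxy)-4,6-dimethylphenyl]-2-methylpropanal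
Conditions: OsO4 (cat.), NaIO4, 2,6-lutidine, dioxane/H2O, rt
Reagents that add atoms: osmium tetroxide, O=[Os](=O)(=O)=O; sodium periodate, [Na+].[O-]I(=O)(=O)=O
Why: Lemieux–Johnson cleavage of the monosubstituted alkene gives the non-enolisable C3 aldehyde and avoids ozone on the electron-rich arene.

Step 7
Reactants: 9 2-[5-benzyloxy-2,3-bis(methoxymethoxy)-4,6-dimethylphenyl]-2-methylpropanal; 10 allylmagnesium bromide
Product: 12 (3S)-2-[5-benzyloxy-2,3-bis(methoxymethoxy)-4,6-dimethylphenyl]-2-methylhex-5-en-3-ol, via diisopinocampheylborinate 11 (not isolated)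
Conditions: 10, (−)-Ipc2BOMe (from (+)-α-pinene), Et2O, −78 °C → rt; then 9, −78 °C; then NaOH aq., H2O2
Reagents that add atoms: none
Why: Brown asymmetric allylboration through a closed chair transition state should transfer allyl to the Si face of this pivalaldehyde-like aldehyde and so set C3 as (S).

Step 8
Reactants: 12 (3S)-homoallylic alcohol
Product: 13 tert-butyldimethylsilyl ether of 12
Conditions: TBSOTf, 2,6-lutidine, CH2Cl2, 0 °C
Reagents that add atoms: tert-butyldimethylsilyl triflate, CC(C)(C)[Si](C)(C)OS(=O)(=O)C(F)(F)F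
Why: The silyl triflate is needed for the neopentyl carbinol, and the bulky silyl ether is the group that later directs the face of ring closure.

Step 9
Reactants: 13 silyl ether
Product: 15 (3S)-4-aryl-3-(tert-butyldimethylsilyloxy)-4-methylpentan-1-ol, via aldehyde 14 (not isolated)
Conditions: OsO4 (cat.), NaIO4, 2,6-lutidine, dioxane/H2O, rt; extractive work-up; then NaBH4, MeOH, 0 °C
Reagents that add atoms: osmium tetroxide, O=[Os](=O)(=O)=O; sodium periodate, [Na+].[O-]I(=O)(=O)=O
Why: Lemieux–Johnson cleavage removes the terminal carbon and borohydride reduction leaves the C1 primary alcohol.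

Step 10
Reactants: 15 primary alcohol
Product: 16 3-[(3S)-3-(tert-butyldimethylsilyloxy)-5-hydroxy-2-methylpentan-2-yl]-4,5-bis(methoxymethoxy)-2,6-dimethylphenol
Conditions: H2 (1 atm), Pd/C, EtOAc, rt
Reagents that add atoms: none
Why: Hydrogenolysis of the aryl benzyl ether frees the C9 phenol while the MOM and silyl ethers are inert.

Step 11
Reactants: 16 phenol alcohol
Product: 17 3-[(3S)-3-(tert-butyldimethylsilyloxy)-5-iodo-2-methylpentan-2-yl]-4,5-bis(methoxymethoxy)-2,6-dimethylphenol
Conditions: I2, PPh3, imidazole, CH2Cl2, 0 °C → rt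
Reagents that add atoms: iodine, II
Why: Appel-type (Garegg–Samuelsson) iodination converts only the primary alcohol, the di-ortho-substituted phenol being unreactive toward the phosphonium reagent.

Step 12
Reactants: 17 iodoalkyl phenol
Product: 19 (6S,8aS)-6-(tert-butyldimethylsilyloxy)-3,4-bis(methoxymethoxy)-2,5,5,8a-tetramethyl-6,7,8,8a-tetrahydronaphthalen-1(5H)-one (rings A and B; C9 ketone, 10β-methyl, 3β-silyloxy), via sodium phenoxide 18 (not isolated)
Conditions: NaH (1.1 equiv), toluene, 0 °C → 90 °C, 0.005 M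
Reagents that add atoms: none
Why: Deprotonation gives sodium phenoxide 18, whose methyl-bearing ortho carbon C10 displaces iodide at C1 in an intramolecular SN2 reaction; this is the known ortho C-alkylation of 2,6-disubstituted phenolates to 6,6-disubstituted cyclohexa-2,4-dienones. Ring A (C10, C1, C2, C3, C4, C5) closes as a six-membered ring in 6-exo-tet mode, and O-alkylation is excluded because it would need an eight-membered ring. The new stereocentre C10 is controlled by C3: in the chair-like transition state the bulky silyloxy group should stay equatorial, since an axial one would be pressed against the π-face at C5/C6 and the axial hydrogen on C1, so the tether folds under the α-face and the methyl is pushed to the β-face, cis to the C3 oxygen. The step needs C10 (ortho) over C6 (para, also a six-membered closure) selectivity. This is secured by a contact ion pair in toluene, where sodium on O9 can assist loss of iodide only in the C10 transition state, and by the C6 methoxymethoxy group, which is twisted out of plane between its two ortho neighbours and shields C6. Preforming the phenoxide with NaH leaves no alkoxide for E2 at the iodide, and high dilution suppresses intermolecular O-alkylation.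

Step 13
Reactants: 20 (R)-malic acid
Product: 21 2-[(2R,4R)-2-tert-butyl-5-oxo-1,3-dioxolan-4-yl]acetic acid
Conditions: pivalaldehyde, TsOH (cat.), H2SO4 (cat.), pentane, reflux (Dean–Stark)
Reagents that add atoms: pivalaldehyde, CC(C)(C)C=O
Why: Seebach acetalisation of the α-hydroxy acid gives the thermodynamically favoured cis-dioxolanone, which stores the configuration of the carbinol carbon (C13) in the acetal centre.

Step 14
Reactants: 21 dioxolanone acid; 22 allyl bromide
Product: 24 2-[(2R,4R)-2-tert-butyl-5-oxo-4-(prop-2-enyl)-1,3-dioxolan-4-yl]acetic acid, via dilithium dianion 23 (not isolated)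
Conditions: LiN(SiMe3)2 (2.2 equiv), THF, −78 °C; 22, −78 → −20 °C; HCl aq.
Reagents that add atoms: none
Why: Alkylation of the dioxolanone enolate (self-regeneration of stereocentres) occurs trans to the tert-butyl group, so allyl takes the place of the former hydrogen and C13 becomes quaternary with defined configuration.

Step 15
Reactants: 24 allylated dioxolanone acid
Product: 25 (2R)-2-(prop-2-enyl)butane-1,2,4-triol
Conditions: LiAlH4, THF, 0 °C → reflux; Fieser work-up
Reagents that add atoms: none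
Why: Hydride reduction of the acid (to C15–OH) and of the acylal carbonyl (to C16–OH) releases the tertiary C13 hydroxyl without touching the stereocentre.

Step 16
Reactants: 25 triol
Product: 26 2-[(4R)-2,2-dimethyl-4-(prop-2-enyl)-1,3-dioxolan-4-yl]ethanol
Conditions: 2,2-dimethoxypropane, TsOH (cat.), acetone, rt
Reagents that add atoms: 2,2-dimethoxypropane, COC(C)(C)OC
Why: Acetonide formation under equilibrating conditions favours the five-membered dioxolane across C13–O and C16–O over the six-membered alternative and leaves C15–OH free.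

Step 17
Reactants: 26 acetonide alcohol
Product: 27 (4R)-4-[2-(benzyloxy)ethyl]-2,2-dimethyl-4-(prop-2-enyl)-1,3-dioxolane
Conditions: NaH, BnBr, nBu4NI (cat.), THF, 0 °C → rt
Reagents that add atoms: benzyl bromide, BrCc1ccccc1
Why: Williamson benzylation protects C15–OH with a group that the later hydrogenation removes.

Step 18
Reactants: 27 benzyl ether
Product: 29 2-[(4R)-4-[2-(benzyloxy)ethyl]-2,2-dimethyl-1,3-dioxolan-4-yl]ethanol, via aldehyde 28 (not isolated)
Conditions: OsO4 (cat.), NaIO4, 2,6-lutidine, dioxane/H2O, rt; extractive work-up; then NaBH4, MeOH, 0 °C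
Reagents that add atoms: osmium tetroxide, O=[Os](=O)(=O)=O; sodium periodate, [Na+].[O-]I(=O)(=O)=O
Why: Lemieux–Johnson cleavage of the allyl group and borohydride reduction give the two-carbon arm C12–C11 ending in a primary alcohol.

Step 19
Reactants: 29 alcohol
Product: 30 (4S)-4-[2-(benzyloxy)ethyl]-4-(2-iodoethyl)-2,2-dimethyl-1,3-dioxolane
Conditions: I2, PPh3, imidazole, CH2Cl2, 0 °C → rt
Reagents that add atoms: iodine, II
Why: Appel-type iodination of the primary alcohol gives the precursor of the side-chain organolithium.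

Step 20
Reactants: 30 side-chain iodide; 19 dienone
Product: 32 C9 tertiary alcohol (side chain on C9, mixture at C9), via organolithium 31 (not isolated)
Conditions: 30, t-BuLi (2.1 equiv), Et2O/pentane, −78 °C; then 19, THF, −78 → 0 °C; NH4Cl aq.
Reagents that add atoms: none
Why: Iodine–lithium exchange followed by 1,2-addition of the primary alkyllithium to the C9 carbonyl of the vinylogous ester, which has no α-hydrogen to enolise; the C9 configuration is irrelevant because C9 becomes sp2 in the next step.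

Step 21
Reactants: 32 C9 tertiary alcohol
Product: 33 cross-conjugated dienone diol (C7 ketone, Δ8, C5=C6–OMOM; free C13 and C16 hydroxyls)
Conditions: AcOH/THF/H2O (3:1:1), 45 °C
Reagents that add atoms: water, O
Why: In this Stork–Danheiser 1,3-carbonyl transposition the tertiary allylic C9 alcohol ionises to a cation stabilised by the C7 oxygen, water adds at C7 and the C7 acetal is lost to leave the Δ8-7-ketone; the same acid hydrolyses the acetonide and should spare the ketone-conjugated C6 enol ether and the hindered C3 silyl ether.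

Step 22
Reactants: 33 dienone diol
Product: 34 C16 tert-butyldimethylsilyl ether of 33
Conditions: TBSCl, imidazole, CH2Cl2, 0 °C
Reagents that add atoms: tert-butyldimethylsilyl chloride, CC(C)(C)[Si](C)(C)Cl
Why: Selective silylation of the primary hydroxyl leaves the tertiary C13 hydroxyl as the only nucleophile, so that a six-membered closure through O16 cannot compete in the next step.

Step 23
Reactants: 34 hydroxy dienone
Product: 36 9α,13-epoxy spiro ether (C7 ketone, 8α-methyl, C5=C6–OMOM), via potassium enolate 35 (not isolated)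
Conditions: KOtBu (0.2 equiv), t-BuOH/THF (1:4), 0 °C → rt
Reagents that add atoms: none
Why: In this intramolecular oxa-Michael addition (5-exo-trig) the C13 alkoxide should attack C9 axially, anti to the C10 methyl, to give the 9α-oxygen, and reversible protonation of the enolate places the C8 methyl equatorial (8α); C13 is not touched.

Step 24
Reactants: 36 spiro ether
Product: 37 5α-H, 6β-OMOM ketone with free C15 hydroxyl
Conditions: H2 (60 bar), Pd(OH)2/C, EtOAc, 40 °C
Reagents that add atoms: none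
Why: Heterogeneous hydrogenation should add both hydrogens syn from the α-face, because the β-face of C5=C6 is blocked by the axial methyls on C4 and C10; this gives 5α-H and the axial 6β-oxygen, and the same catalyst hydrogenolyses the C15 benzyl ether.

Step 25
Reactants: 37 primary alcohol
Product: 39 C15 carboxylic acid, via aldehyde 38 (not isolated)
Conditions: TEMPO (cat.), PhI(OAc)2, MeCN/H2O, rt
Reagents that add atoms: water, O
Why: Oxoammonium oxidation of the primary alcohol to the aldehyde and of its hydrate to the acid is mild and non-enolising, so C6 and C8 are not disturbed.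

Step 26
Reactants: 39 carboxylic acid
Product: 41 3β-hydroxy 15,16-lactone (C6–OMOM), via dihydroxy acid 40 (not isolated)
Conditions: HF·pyridine, pyridine/THF, 0 → 40 °C
Reagents that add atoms: none
Why: Fluoride-mediated cleavage of both silyl ethers frees C16–OH, which lactonises spontaneously onto the C15 acid (γ-lactone, helped by the quaternary C13), and frees C3–OH.

Step 27
Reactants: 41 hydroxy lactone
Product: 42 3β-acetate (C6–OMOM)
Conditions: Ac2O, pyridine, DMAP (cat.), CH2Cl2, rt
Reagents that add atoms: acetic anhydride, CC(=O)OC(C)=O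
Why: Acylation of the equatorial 3β-hydroxyl with a base too weak to open either β-alkoxy carbonyl unit by elimination.

Step 28
Reactants: 42 acetate MOM ether
Product: 44 CNP0325396.1, via dimethylborinate 43 (not isolated)
Conditions: Me2BBr, CH2Cl2, −78 °C; then NaHCO3 aq.
Reagents that add atoms: none
Why: Bromodimethylborane cleaves the acetal-type MOM ether at low temperature (Guindon cleavage) and should leave the acetate, the lactone and the di-tertiary ether; the non-enolising conditions keep the axial 6β-hydroxyl.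

## Compound list

1 | 2,6-dimethylhydroquinone | Cc1cc(O)cc(C)c1O | starting material
2 | prenyl bromide | CC(C)=CCBr | starting material
3 | 2,6-dimethyl-4-(3-methylbut-2-enyloxy)phenol | Cc1cc(OCC=C(C)C)cc(C)c1O | intermediate
4 | 2-benzyloxy-1,3-dimethyl-5-(3-methylbut-2-enyloxy)benzene | Cc1cc(OCC=C(C)C)cc(C)c1OCc1ccccc1 | intermediate
5 | 4-benzyloxy-3,5-dimethyl-2-(2-methylbut-3-en-2-yl)phenol | Oc1cc(C)c(OCc2ccccc2)c(C)c1C(C)(C)C=C | intermediate
6 | 4-benzyloxy-3,5-dimethyl-6-(2-methylbut-3-en-2-yl)cyclohexa-3,5-diene-1,2-dione (not isolated) | O=C1C(=O)C(C)=C(OCc2ccccc2)C(C)=C1C(C)(C)C=C | intermediate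
7 | 4-benzyloxy-3,5-dimethyl-6-(2-methylbut-3-en-2-yl)benzene-1,2-diol | Oc1c(O)c(C)c(OCc2ccccc2)c(C)c1C(C)(C)C=C | intermediate
8 | 1-benzyloxy-3,4-bis(methoxymethoxy)-2,6-dimethyl-5-(2-methylbut-3-en-2-yl)benzene | COCOc1c(OCOC)c(C)c(OCc2ccccc2)c(C)c1C(C)(C)C=C | intermediate
9 | 2-[5-benzyloxy-2,3-bis(methoxymethoxy)-4,6-dimethylphenyl]-2-methylpropanal | COCOc1c(OCOC)c(C)c(OCc2ccccc2)c(C)c1C(C)(C)C=O | intermediate
10 | allylmagnesium bromide | C=CC[Mg]Br | starting material
11 | diisopinocampheylborinate of 12 (not isolated) | COCOc1c(OCOC)c(C)c(OCc2ccccc2)c(C)c1C(C)(C)[C@H](CC=C)OB([C@@H]1C[C@@H]2C[C@H]([C@H]1C)C2(C)C)[C@@H]1C[C@@H]2C[C@H]([C@H]1C)C2(C)C | intermediate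
12 | (3S)-2-[5-benzyloxy-2,3-bis(methoxymethoxy)-4,6-dimethylphenyl]-2-methylhex-5-en-3-ol | COCOc1c(OCOC)c(C)c(OCc2ccccc2)c(C)c1C(C)(C)[C@@H](O)CC=C | intermediate
13 | tert-butyldimethylsilyl ether of 12 | COCOc1c(OCOC)c(C)c(OCc2ccccc2)c(C)c1C(C)(C)[C@@H](O[Si](C)(C)C(C)(C)C)CC=C | intermediate
14 | (3S)-4-aryl-3-(tert-butyldimethylsilyloxy)-4-methylpentanal (not isolated) | COCOc1c(OCOC)c(C)c(OCc2ccccc2)c(C)c1C(C)(C)[C@@H](O[Si](C)(C)C(C)(C)C)CC=O | intermediate
15 | (3S)-4-aryl-3-(tert-butyldimethylsilyloxy)-4-methylpentan-1-ol | COCOc1c(OCOC)c(C)c(OCc2ccccc2)c(C)c1C(C)(C)[C@@H](O[Si](C)(C)C(C)(C)C)CCO | intermediate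
16 | 3-[(3S)-3-(tert-butyldimethylsilyloxy)-5-hydroxy-2-methylpentan-2-yl]-4,5-bis(methoxymethoxy)-2,6-dimethylphenol | Cc1c(O)c(C)c(OCOC)c(OCOC)c1C(C)(C)[C@@H](O[Si](C)(C)C(C)(C)C)CCO | intermediate
17 | 3-[(3S)-3-(tert-butyldimethylsilyloxy)-5-iodo-2-methylpentan-2-yl]-4,5-bis(methoxymethoxy)-2,6-dimethylphenol (key-step precursor) | Cc1c(O)c(C)c(OCOC)c(OCOC)c1C(C)(C)[C@@H](O[Si](C)(C)C(C)(C)C)CCI | intermediate
18 | sodium phenoxide of 17 (not isolated) | Cc1c([O-])c(C)c(OCOC)c(OCOC)c1C(C)(C)[C@@H](O[Si](C)(C)C(C)(C)C)CCI.[Na+] | intermediate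
19 | (6S,8aS)-6-(tert-butyldimethylsilyloxy)-3,4-bis(methoxymethoxy)-2,5,5,8a-tetramethyl-6,7,8,8a-tetrahydronaphthalen-1(5H)-one (key-step product) | CC1=C(OCOC)C(OCOC)=C2C(C)(C)[C@@H](O[Si](C)(C)C(C)(C)C)CC[C@]2(C)C1=O | intermediate
20 | (R)-malic acid | OC(=O)C[C@@H](O)C(=O)O | starting material
21 | 2-[(2R,4R)-2-tert-butyl-5-oxo-1,3-dioxolan-4-yl]acetic acid (cis) | OC(=O)C[C@H]1O[C@@H](C(C)(C)C)OC1=O | intermediate
22 | allyl bromide | C=CCBr | starting material
23 | dilithium carboxylate enolate of 21 (not isolated) | [Li+].[Li+].[O-]C(=O)CC1=C([O-])O[C@H](C(C)(C)C)O1 | intermediate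
24 | 2-[(2R,4R)-2-tert-butyl-5-oxo-4-(prop-2-enyl)-1,3-dioxolan-4-yl]acetic acid | OC(=O)C[C@@]1(CC=C)O[C@@H](C(C)(C)C)OC1=O | intermediate
25 | (2R)-2-(prop-2-enyl)butane-1,2,4-triol | OCC[C@@](CO)(CC=C)O | intermediate
26 | 2-[(4R)-2,2-dimethyl-4-(prop-2-enyl)-1,3-dioxolan-4-yl]ethanol | OCC[C@]1(CC=C)COC(C)(C)O1 | intermediate
27 | (4R)-4-[2-(benzyloxy)ethyl]-2,2-dimethyl-4-(prop-2-enyl)-1,3-dioxolane | c1ccccc1COCC[C@]2(CC=C)COC(C)(C)O2 | intermediate
28 | 2-[(4S)-4-[2-(benzyloxy)ethyl]-2,2-dimethyl-1,3-dioxolan-4-yl]acetaldehyde (not isolated) | c1ccccc1COCC[C@]2(CC=O)COC(C)(C)O2 | intermediate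
29 | 2-[(4R)-4-[2-(benzyloxy)ethyl]-2,2-dimethyl-1,3-dioxolan-4-yl]ethanol | c1ccccc1COCC[C@]2(CCO)COC(C)(C)O2 | intermediate
30 | (4S)-4-[2-(benzyloxy)ethyl]-4-(2-iodoethyl)-2,2-dimethyl-1,3-dioxolane | c1ccccc1COCC[C@]2(CCI)COC(C)(C)O2 | intermediate
31 | organolithium from 30 (C11–Li; not isolated) | c1ccccc1COCC[C@]2(CC[Li])COC(C)(C)O2 | intermediate
32 | C9 tertiary alcohol: dienol ether of rings A and B carrying the acetonide side chain on C9 (mixture at C9) | CC1=C(OCOC)C(OCOC)=C2C(C)(C)[C@@H](O[Si](C)(C)C(C)(C)C)CC[C@]2(C)C1(O)CC[C@@]3(CCOCc4ccccc4)COC(C)(C)O3 | intermediate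
33 | cross-conjugated dienone diol: C7 ketone, Δ8, C5=C6–OMOM, 3β-OTBS, side chain with free C13–OH and C16–OH, C15–OBn | CC1=C(CC[C@](O)(CO)CCOCc2ccccc2)[C@@]2(C)CC[C@H](O[Si](C)(C)C(C)(C)C)C(C)(C)C2=C(OCOC)C1=O | intermediate
34 | C16 tert-butyldimethylsilyl ether of 33 | CC1=C(CC[C@](O)(CO[Si](C)(C)C(C)(C)C)CCOCc2ccccc2)[C@@]2(C)CC[C@H](O[Si](C)(C)C(C)(C)C)C(C)(C)C2=C(OCOC)C1=O | intermediate
35 | potassium C7 enolate of 36 (not isolated) | [K+].CC(C)(C)[Si](C)(C)O[C@H]1CC[C@@]2(C)C(=C(OCOC)C([O-])=C(C)[C@]23CC[C@](CO[Si](C)(C)C(C)(C)C)(CCOCc4ccccc4)O3)C1(C)C | intermediate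
36 | 9α,13-epoxy spiro ether: C7 ketone, 8α-methyl, C5=C6–OMOM, 3β-OTBS, C16–OTBS, C15–OBn | CC(C)(C)[Si](C)(C)O[C@H]1CC[C@@]2(C)C(=C(OCOC)C(=O)[C@@H](C)[C@]23CC[C@](CO[Si](C)(C)C(C)(C)C)(CCOCc4ccccc4)O3)C1(C)C | intermediate
37 | 5α-H, 6β-OMOM 7-ketone with free C15–OH | CC(C)(C)[Si](C)(C)O[C@H]1CC[C@@]2(C)[C@@H]([C@H](OCOC)C(=O)[C@@H](C)[C@]23CC[C@](CO[Si](C)(C)C(C)(C)C)(CCO)O3)C1(C)C | intermediate
38 | C15 aldehyde of 37 (not isolated) | CC(C)(C)[Si](C)(C)O[C@H]1CC[C@@]2(C)[C@@H]([C@H](OCOC)C(=O)[C@@H](C)[C@]23CC[C@](CO[Si](C)(C)C(C)(C)C)(CC=O)O3)C1(C)C | intermediate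
39 | C15 carboxylic acid | CC(C)(C)[Si](C)(C)O[C@H]1CC[C@@]2(C)[C@@H]([C@H](OCOC)C(=O)[C@@H](C)[C@]23CC[C@](CO[Si](C)(C)C(C)(C)C)(CC(=O)O)O3)C1(C)C | intermediate
40 | 3,16-dihydroxy C15 acid (not isolated) | O[C@H]1CC[C@@]2(C)[C@@H]([C@H](OCOC)C(=O)[C@@H](C)[C@]23CC[C@](CO)(CC(=O)O)O3)C1(C)C | intermediate
41 | 3β-hydroxy-6β-(methoxymethoxy)-7-oxo-9α,13-epoxylabdan-15,16-olide | O[C@H]1CC[C@@]2(C)[C@@H]([C@H](OCOC)C(=O)[C@@H](C)[C@]23CC[C@@]4(COC(=O)C4)O3)C1(C)C | intermediate
42 | 3β-acetoxy-6β-(methoxymethoxy)-7-oxo-9α,13-epoxylabdan-15,16-olide | CC(=O)O[C@H]1CC[C@@]2(C)[C@@H]([C@H](OCOC)C(=O)[C@@H](C)[C@]23CC[C@@]4(COC(=O)C4)O3)C1(C)C | intermediate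
43 | C6 dimethylborinate of the target (not isolated) | CC(=O)O[C@H]1CC[C@@]2(C)[C@@H]([C@H](OB(C)C)C(=O)[C@@H](C)[C@]23CC[C@@]4(COC(=O)C4)O3)C1(C)C | intermediate
44 | CNP0325396.1 (3β-acetoxy-6β-hydroxy-7-oxo-9α,13-epoxylabdan-15,16-olide) | CC(=O)O[C@H]1CC[C@@]2(C)[C@@H]([C@H](O)C(=O)[C@@H](C)[C@]23CC[C@@]2(COC(=O)C2)O3)C1(C)C | target

## Step count and risks

Total step count: 28. Longest linear sequence: 21 steps (steps 1–12, then 20–28); the side chain (steps 13–19) joins at step 20.

Steps most likely to fail: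

1. Step 12. The closure may take the other face of C10 (methyl trans to the C3 oxygen) or leak to the para carbon C6. The equatorial preference of the silyloxy group next to the gem-dimethyl carbon is not large, so the sense and size of the facial bias are the main uncertainty.
 Fallback: it sets out from aldehyde 9 and comes back at dienone 19, and makes the route independent of the sense of induction by correcting C3 after ring closure. Allylboration of 9 with the antipodal borane (from (+)-Ipc2BOMe) would give, through borinate F1, the (R)-carbinol F2. Steps 8–11 applied unchanged would give silyl ether F3, aldehyde F4 (not isolated), alcohol F5, phenol F6 and iodide F7. Ring closure as in step 12, through phenoxide F8, would then give the (3R,10S)-dienone F9, in which C10 is correct if the methyl is delivered trans. Desilylation with nBu4NF gives alcohol F10 and Dess–Martin periodinane gives the 3-ketone F11. NaBH4 at −40 °C should deliver hydride axially from the α-face, the known course for 4,4-dimethyl-3-ketones, to give the equatorial 3β-alcohol F12, which TBSOTf and 2,6-lutidine convert into 19.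

2. Step 24. The tetrasubstituted C5=C6 enol ether lies between two quaternary carbons and may resist hydrogenation, or hydrogen may reach the ketone first.
 Fallback: it sets out from 36 and comes back at 37, and replaces surface hydrogenation by a dissolving-metal conjugate reduction. Li in NH3/THF with one equivalent of t-BuOH at −78 °C transfers electrons to the enone, C5 is protonated axially to give the trans ring fusion (5α-H), and the benzyl ether is cleaved in the same flask. After excess lithium is destroyed with isoprene, the dilithium enolate alkoxide F14 is protonated at C6 by NH4Cl from the open α-face (the β-face is blocked by the 4β- and 10β-methyls), which should leave the 6β-oxygen.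

3. Step 23. The conjugate addition may stop on the side of the open enone, or the base may move the C8=C9 double bond out of conjugation by deprotonation at C11.
 Fallback: it sets out from 34 and comes back at 36, and replaces the catalytic equilibration by a stoichiometric anionic closure with capture. KN(SiMe3)2 (1.1 equiv) in THF at −78 °C followed by Et3SiCl traps the cyclised enolate as the triethylsilyl enol ether F13, which cannot revert. nBu4NF buffered with AcOH at −40 °C then protonates C8 axially from the β-face to give the 8α-methyl ketone 36.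

## Further compounds

F1 | step 12 | antipodal diisopinocampheylborinate of F2 (not isolated) | COCOc1c(OCOC)c(C)c(OCc2ccccc2)c(C)c1C(C)(C)[C@@H](CC=C)OB([C@H]1C[C@H]2C[C@@H]([C@@H]1C)C2(C)C)[C@H]1C[C@H]2C[C@@H]([C@@H]1C)C2(C)C
F2 | step 12 | (3R)-2-[5-benzyloxy-2,3-bis(methoxymethoxy)-4,6-dimethylphenyl]-2-methylhex-5-en-3-ol | COCOc1c(OCOC)c(C)c(OCc2ccccc2)c(C)c1C(C)(C)[C@H](O)CC=C
F3 | step 12 | tert-butyldimethylsilyl ether of F2 | COCOc1c(OCOC)c(C)c(OCc2ccccc2)c(C)c1C(C)(C)[C@H](O[Si](C)(C)C(C)(C)C)CC=C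
F4 | step 12 | (3R)-4-aryl-3-(tert-butyldimethylsilyloxy)-4-methylpentanal (not isolated) | COCOc1c(OCOC)c(C)c(OCc2ccccc2)c(C)c1C(C)(C)[C@H](O[Si](C)(C)C(C)(C)C)CC=O
F5 | step 12 | (3R)-4-aryl-3-(tert-butyldimethylsilyloxy)-4-methylpentan-1-ol | COCOc1c(OCOC)c(C)c(OCc2ccccc2)c(C)c1C(C)(C)[C@H](O[Si](C)(C)C(C)(C)C)CCO
F6 | step 12 | (3R)-epimer of phenol 16 | Cc1c(O)c(C)c(OCOC)c(OCOC)c1C(C)(C)[C@H](O[Si](C)(C)C(C)(C)C)CCO
F7 | step 12 | (3R)-epimer of iodide 17 | Cc1c(O)c(C)c(OCOC)c(OCOC)c1C(C)(C)[C@H](O[Si](C)(C)C(C)(C)C)CCI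
F8 | step 12 | sodium phenoxide of F7 (not isolated) | Cc1c([O-])c(C)c(OCOC)c(OCOC)c1C(C)(C)[C@H](O[Si](C)(C)C(C)(C)C)CCI.[Na+]
F9 | step 12 | (3R,10S)-dienone, the C3 epimer of 19 | CC1=C(OCOC)C(OCOC)=C2C(C)(C)[C@H](O[Si](C)(C)C(C)(C)C)CC[C@]2(C)C1=O
F10 | step 12 | (3R,10S)-3-hydroxy dienone | CC1=C(OCOC)C(OCOC)=C2C(C)(C)[C@H](O)CC[C@]2(C)C1=O
F11 | step 12 | (10S)-3-oxo dienone | CC1=C(OCOC)C(OCOC)=C2C(C)(C)C(=O)CC[C@]2(C)C1=O
F12 | step 12 | (3S,10S)-3-hydroxy dienone | CC1=C(OCOC)C(OCOC)=C2C(C)(C)[C@@H](O)CC[C@]2(C)C1=O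
F13 | step 23 | C7 triethylsilyl enol ether of 36 | CC(C)(C)[Si](C)(C)O[C@H]1CC[C@@]2(C)C(=C(OCOC)C(O[Si](CC)(CC)CC)=C(C)[C@]23CC[C@](CO[Si](C)(C)C(C)(C)C)(CCOCc4ccccc4)O3)C1(C)C
F14 | step 24 | dilithium C7 enolate C15 alkoxide of 37 (not isolated) | [Li+].[Li+].CC(C)(C)[Si](C)(C)O[C@H]1CC[C@@]2(C)[C@@H](C(OCOC)=C([O-])[C@@H](C)[C@]23CC[C@](CO[Si](C)(C)C(C)(C)C)(CC[O-])O3)C1(C)C
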